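**Strategy.** The route rests on the C2–C3 bond of the dihydrofuran ring. C2 (bound to ring oxygen O1 and the isopropenyl group) and C3 (the benzylic carbinol carbon on C3a) both carry oxygen, so they are joined reductively. A nickel-catalysed, ligand-controlled methylative cyclisation of an aryl allenyl ether onto its ortho formyl group forms C2–C3, delivers the isopropenyl methyl from Me2Zn and sets both stereocentres cis (2R,3R) in one operation. The precursor is 5-acetyl-4-hydroxy-2-(allenyloxy)benzaldehyde, made from a fluorohydroxyacetophenone. Mitsunobu esterification with the Z acid then inverts C3 to the trans (2R,3S) ester.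

Key step: step 5

Remark: the SMILES is read as the (2R,3S) isomer with the C2 isopropenyl and C3 acyloxy groups trans; in step 5 the ligand antipode that gives (2R,3R)-8 is meant, to be fixed by a preliminary screen.

Step 1
Reactants: 1 1-(2-fluoro-4-hydroxyphenyl)ethan-1-one
Product: 2 5-acetyl-4-fluoro-2-hydroxybenzaldehyde
Conditions: MgCl2, Et3N, (CH2O)n, MeCN, reflux; aq HCl
Reagents that add atoms: paraformaldehyde (as formaldehyde) C=O
Why: Casnati–Skattebøl ortho-formylation: the magnesium phenoxide directs formaldehyde to the ortho position, the site not flanked by fluorine reacts for steric reasons, and a second formaldehyde oxidises the benzylic alkoxide by hydride transfer, so the formyl group enters para to fluorine and meta to the acetyl group.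

Step 2
Reactants: 2 5-acetyl-4-fluoro-2-hydroxybenzaldehyde
Product: 3 5-acetyl-4-fluoro-2-(prop-2-yn-1-yloxy)benzaldehyde
Conditions: propargyl bromide, K2CO3, acetone, rt
Reagents that add atoms: propargyl bromide C#CCBr
Why: Williamson etherification of the acidic salicylaldehyde-type phenol by SN2 reaction with propargyl bromide, which at room temperature should outrun attack of the weakly nucleophilic phenoxide on the activated C–F bond.

Step 3
Reactants: 3 5-acetyl-4-fluoro-2-(prop-2-yn-1-yloxy)benzaldehyde
Product: 5 5-acetyl-4-hydroxy-2-(prop-2-yn-1-yloxy)benzaldehyde, via O-aryl acetohydroxamate 4 (not isolated)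
Conditions: AcNHOH, K2CO3, DMSO, 25–50 °C; aq citric acid
Reagents that add atoms: acetohydroxamic acid CC(=O)NO
Why: Nucleophilic aromatic substitution (SNAr) of the fluoride, activated by the ortho acetyl and para formyl groups, by the hydroxamate oxygen followed by Lossen-type fragmentation of the O-aryl hydroxamate (hydroxide-surrogate hydroxylation), which frees the phenol without hydroxide and so spares the aldehyde and the methyl ketone.

Step 4
Reactants: 5 5-acetyl-4-hydroxy-2-(prop-2-yn-1-yloxy)benzaldehyde
Product: 6 5-acetyl-4-hydroxy-2-(propa-1,2-dien-1-yloxy)benzaldehyde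
Conditions: KOtBu (1.4 equiv), THF/t-BuOH, 0 °C to rt; aq NH4Cl
Reagents that add atoms: none
Why: Base-mediated propargyl-to-allenyl prototropic isomerisation of an aryl propargyl ether, in which the first equivalent of KOtBu forms the phenoxide that, as a vinylogous carboxylate, should shield the ortho acetyl and para formyl groups from enolisation and addition.

Step 5
Reactants: 6 5-acetyl-4-hydroxy-2-(propa-1,2-dien-1-yloxy)benzaldehyde
Product: 8 1-[(2R,3R)-3,6-dihydroxy-2-(prop-1-en-2-yl)-2,3-dihydro-1-benzofuran-5-yl]ethan-1-one, via methylzinc alkoxide 7 (not isolated)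
Conditions: Ni(cod)2 (10 mol%), spirobiindane phosphoramidite ligand SIPHOS-PE (12 mol%), Me2Zn (3.5 equiv), THF/toluene, 0 °C, slow addition of 6; aq NH4Cl
Reagents that add atoms: dimethylzinc C[Zn]C
Why: Proposed new method: zerovalent nickel carrying the chiral monodentate phosphoramidite is expected to bind the formyl group and the oxygen-substituted C=C of the allene and to undergo oxidative cyclisation to a cis-fused oxanickelacycle (this forms the C2–C3 bond), after which methyl transfer from zinc to nickel and C–C reductive elimination place the methyl group on the central allene carbon, which becomes the isopropenyl group. The closest known reactions are the racemic nickel-catalysed alkylative cyclisation of allenyl aldehydes with organozincs, which gives cis-2-isopropenyl cycloalkanols, and the enantioselective nickel/spiro-phosphoramidite alkylative coupling of alkynes with aldehydes and Me2Zn; their combination on an aryl allenyl ether under ligand control is not established. The dihydrofuran ring closes in a 5-exo-trig mode on the aldehyde carbonyl. C2 and C3 are set together: the cis relation follows from the five-membered metallacycle, which holds the nickel-bound oxygen on C3 and the nickel-bound carbon on C2 on the same face, and the absolute configuration (2R,3R) is set by the ligand in the oxidative cyclisation. The step needs regioselectivity (C–C bond at the oxygen-bearing allene terminus, methyl on the central carbon) and chemoselectivity for the aldehyde over the acetyl ketone; the three-atom tether lets only the proximal allene carbon reach the formyl carbon in a five-membered ring, and the ketone is held as a chelated zinc phenoxide that does not take part.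

Step 6
Reactants: 9 but-2-yn-1-ol
Product: 11 (2Z)-3-iodobut-2-en-1-ol, via cyclic alkenylalanate 10 (not isolated)
Conditions: Na[AlH2(OCH2CH2OCH3)2] (Red-Al), THF, 0 °C to rt; EtOAc; then I2, −78 to 0 °C
Reagents that add atoms: iodine II
Why: Hydroxyl-directed trans-hydroalumination of the propargylic alcohol through the five-membered alkoxyalanate puts aluminium on C3 anti to the new C2–H bond, and iodinolysis with retention should give the Z iodide that fixes the alkene geometry of the side chain.

Step 7
Reactants: 11 (2Z)-3-iodobut-2-en-1-ol
Product: 12 (2Z)-3-iodobut-2-en-1-yl acetate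
Conditions: Ac2O, pyridine, DMAP (cat.), CH2Cl2, 0 °C
Reagents that add atoms: acetic anhydride CC(=O)OC(C)=O
Why: Standard O-acetylation (nucleophilic catalysis by DMAP), done before the carboxyl group is introduced so that the Z hydroxy acid can never lactonise to the butenolide.

Step 8
Reactants: 12 (2Z)-3-iodobut-2-en-1-yl acetate
Product: 13 (2Z)-4-(acetyloxy)-2-methylbut-2-enoic acid
Conditions: Pd(OAc)2 (5 mol%), PPh3 (10 mol%), CO (1 atm), H2O, Et3N, DMF, 40 °C; aq citric acid
Reagents that add atoms: carbon monoxide [C-]#[O+]; water O
Why: Palladium-catalysed hydroxycarbonylation of a vinyl iodide (oxidative addition, CO insertion, hydrolysis of the acylpalladium species) proceeds with retention of the Z geometry, and oxidative addition to the C–I bond under CO should outpace ionisation of the primary allylic acetate.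

Step 9
Reactants: 8 1-[(2R,3R)-3,6-dihydroxy-2-(prop-1-en-2-yl)-2,3-dihydro-1-benzofuran-5-yl]ethan-1-one; 13 (2Z)-4-(acetyloxy)-2-methylbut-2-enoic acid
Product: 15 (2R,3S)-5-acetyl-6-hydroxy-2-(prop-1-en-2-yl)-2,3-dihydro-1-benzofuran-3-yl (2Z)-4-(acetyloxy)-2-methylbut-2-enoate, via alkoxyphosphonium carboxylate 14 (not isolated)
Conditions: PPh3, DIAD, THF, −20 °C to rt
Reagents that add atoms: none
Why: Mitsunobu esterification: SN2 attack of the carboxylate on the alkoxyphosphonium ion inverts C3 (R to S) and turns the cis alcohol into the trans ester while C2 is untouched, and because the acid reacts as a carboxylate nucleophile its Z double bond cannot isomerise through an activated acyl species.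

**Compound list**

1 | 1-(2-fluoro-4-hydroxyphenyl)ethan-1-one | CC(=O)c1ccc(O)cc1F | starting material
2 | 5-acetyl-4-fluoro-2-hydroxybenzaldehyde | CC(=O)c1cc(C=O)c(O)cc1F | intermediate
3 | 5-acetyl-4-fluoro-2-(prop-2-yn-1-yloxy)benzaldehyde | CC(=O)c1cc(C=O)c(OCC#C)cc1F | intermediate
4 | N-{[2-acetyl-4-formyl-5-(prop-2-yn-1-yloxy)phenyl]oxy}acetamide (not isolated) | CC(=O)NOc1cc(OCC#C)c(C=O)cc1C(C)=O | intermediate
5 | 5-acetyl-4-hydroxy-2-(prop-2-yn-1-yloxy)benzaldehyde | CC(=O)c1cc(C=O)c(OCC#C)cc1O | intermediate
6 | 5-acetyl-4-hydroxy-2-(propa-1,2-dien-1-yloxy)benzaldehyde | CC(=O)c1cc(C=O)c(OC=C=C)cc1O | intermediate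
7 | bis(methylzinc) alkoxide-phenoxide of 8 (not isolated) | C=C(C)[C@H]1Oc2cc(O[Zn]C)c(C(C)=O)cc2[C@H]1O[Zn]C | intermediate
8 | 1-[(2R,3R)-3,6-dihydroxy-2-(prop-1-en-2-yl)-2,3-dihydro-1-benzofuran-5-yl]ethan-1-one (cis) | C=C(C)[C@H]1Oc2cc(O)c(C(C)=O)cc2[C@H]1O | intermediate
9 | but-2-yn-1-ol | CC#CCO | starting material
10 | sodium 2,2-bis(2-methoxyethoxy)-3-methyl-2,5-dihydro-1,2-oxaluminol-2-uide (not isolated) | [Na+].CC1=CCO[Al-]1(OCCOC)OCCOC | intermediate
11 | (2Z)-3-iodobut-2-en-1-ol | C/C(I)=C/CO | intermediate
12 | (2Z)-3-iodobut-2-en-1-yl acetate | C/C(I)=C/COC(C)=O | intermediate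
13 | (2Z)-4-(acetyloxy)-2-methylbut-2-enoic acid | OC(=O)/C(C)=C\COC(C)=O | intermediate
14 | {[(2R,3R)-5-acetyl-6-hydroxy-2-(prop-1-en-2-yl)-2,3-dihydro-1-benzofuran-3-yl]oxy}triphenylphosphonium (2Z)-4-(acetyloxy)-2-methylbut-2-enoate (not isolated) | C=C(C)[C@H]1Oc2cc(O)c(C(C)=O)cc2[C@H]1O[P+](c1ccccc1)(c1ccccc1)c1ccccc1.[O-]C(=O)/C(C)=C\COC(C)=O | intermediate
15 | (2R,3S)-5-acetyl-6-hydroxy-2-(prop-1-en-2-yl)-2,3-dihydro-1-benzofuran-3-yl (2Z)-4-(acetyloxy)-2-methylbut-2-enoate (CNP0273504.1) | C=C(C)[C@H]1Oc2cc(O)c(C(C)=O)cc2[C@@H]1OC(=O)/C(C)=C\COC(C)=O | target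

**Step count.** Total: 9 steps. Longest linear sequence: 6 steps (steps 1–5 and 9); steps 6–8 build the acid.

**Steps most likely to fail**

Step 5 (Proposed new method). The enantiofacial discrimination in the oxidative cyclisation may be insufficient, a ligand-free background reaction may erode the enantiomeric purity, or the allenyl ether may oligomerise at nickel. The fallback uses known chemistry, sets out from 6 and comes back at 8. The established racemic protocol (Ni(cod)2, Me2Zn, Ti(OiPr)4, THF, 0 °C, no chiral ligand) should give the racemic cis alcohol F1. Lipase-catalysed kinetic resolution (Amano lipase PS, vinyl acetate, MTBE, 30 °C) is then expected, by the Kazlauskas rule, to acetylate the (2S,3S) enantiomer to the acetate F2 and to leave (2R,3R)-8, which is separated by chromatography and carried into step 9.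

Step 4. Base-induced aldol-type condensation between the acetyl and formyl groups, or addition of the propargylic or allenic carbanion to the ortho formyl group, may compete with the prototropic shift. The fallback sets out from 5 and comes back at 6. The formyl group is reduced chemoselectively (NaBH4, MeOH/THF, −40 °C; the chelated aryl ketone is much slower) to the benzylic alcohol F3. KOtBu isomerisation of F3, which carries no electrophilic aldehyde, should give the allenyl ether alcohol F4, and MnO2 (CH2Cl2, rt) oxidises the benzylic alcohol to give 6.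

Step 9. Anti elimination of the oxyphosphonium intermediate toward the aromatic benzofuran, or ionisation at the electron-rich benzylic carbon with loss of clean inversion, may intervene. The fallback sets out from 8 and comes back at 15. Compound 8 is converted with Cl3CCN and catalytic DBU (CH2Cl2, 0 °C) into the cis trichloroacetimidate F5, which is stirred with acid 13 in toluene at rt without promoter. Protonation by the acid, ionisation to the benzylic cation and capture of the carboxylate on the face anti to the C2 isopropenyl group should give the trans ester 15 in a stereoconvergent SN1 esterification, again without activating the carboxyl group.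

**Further compounds**

F1 | step 5 | racemic cis-1-[3,6-dihydroxy-2-(prop-1-en-2-yl)-2,3-dihydro-1-benzofuran-5-yl]ethan-1-one | C=C(C)[C@H]1Oc2cc(O)c(C(C)=O)cc2[C@H]1O.C=C(C)[C@@H]1Oc2cc(O)c(C(C)=O)cc2[C@@H]1O
F2 | step 5 | (2S,3S)-5-acetyl-6-hydroxy-2-(prop-1-en-2-yl)-2,3-dihydro-1-benzofuran-3-yl acetate | C=C(C)[C@@H]1Oc2cc(O)c(C(C)=O)cc2[C@@H]1OC(C)=O
F3 | step 4 | 1-[2-hydroxy-5-(hydroxymethyl)-4-(prop-2-yn-1-yloxy)phenyl]ethan-1-one | CC(=O)c1cc(CO)c(OCC#C)cc1O
F4 | step 4 | 1-[2-hydroxy-5-(hydroxymethyl)-4-(propa-1,2-dien-1-yloxy)phenyl]ethan-1-one | CC(=O)c1cc(CO)c(OC=C=C)cc1O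
F5 | step 9 | (2R,3R)-5-acetyl-6-hydroxy-2-(prop-1-en-2-yl)-2,3-dihydro-1-benzofuran-3-yl 2,2,2-trichloroethanimidate | C=C(C)[C@H]1Oc2cc(O)c(C(C)=O)cc2[C@H]1OC(=N)C(Cl)(Cl)Cl
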